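## Structural features

The target is a 2,3-trans-dihydroflavonol: a chroman-4-one (ring C: O1, C2, C3, C4) fused to a fully substituted phloroglucinol-type ring A, with a 2,4-dihydroxyphenyl ring B on C2. Ring A has no free position: C5–OH (chelated to C4=O), a 3-hydroxy-3-methylbutyl chain on C6, C7–OH, a lavandulyl chain on C8, C8a–O1 and C4a–C4. Because the C6 and C8 chains differ, the oxygen that becomes O1 must be the one next to the lavandulyl-bearing carbon. C2 (R) and C3 (R) are adjacent, with aryl and hydroxyl trans; the third stereocentre (S) is in the lavandulyl chain, two bonds from C8, too remote to control or be controlled by C2/C3. Fragile groups are the tertiary alcohol and the two lavandulyl olefins next to free phenols (acid closes chroman rings), the β-aryloxy ketone (base opens ring C by retro-oxa-Michael reaction; the 2',4'-dioxygenated ring B makes C2–O1 easy to ionise) and the α-ketol (C3 epimerisation, oxidation to the flavonol). The real difficulty is to place two different carbon chains and O1 unambiguously on ring A, to set C2/C3 absolutely and independently of the remote centre, and to finish without strong acid or base. The key step exploits that C2 is the β-carbon of a vinylogous ester in the corresponding chromone, a flat precursor in which O1–C8a already exists: C2–C1' is made last by enantioselective 1,4-addition, and the C4 enolate then takes the C3 hydroxyl anti to the new aryl group.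

## Logic of the disconnections

**29 ⇒ 27 (through 28).** Bonds cut: four aryl O–CH2 acetal bonds and the tertiary O–Si bond. All hydroxyls except 3-OH are masked until the end so that enolate chemistry and cross-couplings are possible. The forward step must avoid protic strong acid, so a buffered silyl triflate cleavage followed by fluoride is planned.

**27 ⇒ 25.** Bond cut: C3–O. With C2 in place, an electrophilic oxygen adds to the C3=C4 enolate on the face away from ring B, giving the trans relation. This removes one stereocentre and the α-ketol. The demand is that the enolate is oxidised before it can expel O1.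

**25 ⇒ 24 + 15 (key).** Bond cut: C2–C1'. This removes the whole ring C stereochemical problem: 24 has only the side-chain stereocentre and a flat pyranone whose O1–C8a bond fixes the ring A regiochemistry. Ring B arrives in one convergent operation. The demand is catalyst-controlled face selection at C2 and protonation of the metal enolate faster than ring opening.

**24 ⇒ 22 + 9 (through 23).** Bond cut: C8–C1''. The olefin-bearing, stereodefined chain is introduced after both electrophilic iodinations, so no olefin meets an iodonium source. The demand is an sp2–sp3 coupling at a di-ortho-oxygenated position without β-hydride elimination; the stereocentre is β to the metal and not involved.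

**22 ⇒ 21 ⇒ 20.** Bonds cut: O5–CH2 and C8–I. In 20, C8 is the only free ring A position, so the halogenation needs no selectivity; O5 is capped afterwards, since the free phenol activates the ring for this iodination.

**20 ⇒ 18 + 11 (through 19); 11 ⇒ 10.** Bond cut: C6–CH2. The tertiary carbinol arrives complete and protected by B-alkyl coupling, so no organomagnesium reagent meets the pyranone. The hydroboration is done on the small alkene only.

**18 ⇒ 17 ⇒ 16.** Bonds cut: C6–I and O7–CH2. The innate difference between the acidic 7-OH and the chelated 5-OH of 16 allows mono-protection, and the free chelated phenol then directs iodine to its ortho position C6. This is the only regiochemical selectivity the route has to win, and it is won on a three-step-old intermediate.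

**9 ⇒ 8 ⇒ 7 ⇒ 4 + 5 (through 6); 4 ⇒ 1 + 2 (through 3).** Bond cut: stereocentre–CH2 of the prenyl arm. Auxiliary-controlled α-alkylation of a dienolate sets the only side-chain stereocentre and forms the isopropenyl group by deconjugation. The demand is α- over γ-alkylation and no epimerisation on reduction.

**15 ⇒ 13 ⇒ 12 (through 14).** Bonds cut: C–B and two O–CH2. Bromine–lithium exchange places boron at C1 of the resorcinol unit, which direct lithiation would not do.

## Other disconnections considered

Alternative 1: Cut O1–C2, with C3–O traced to an epoxide; this is the chalcone epoxide route that comes to mind first. Forward: Claisen–Schmidt condensation to the per-methoxymethyl (MOM) chalcone A1, Julia–Colonna-type epoxidation to the (2R,3S)-epoxide A2, then acid-induced loss of the ortho acetals and 6-endo opening of the epoxide at the benzylic carbon with inversion. Grounds against: in A2 both ortho oxygens of ring A are flanked by carbon chains, so either can open the epoxide and 6- and 8-lavandulyl isomers are both expected unless a differentiated protection pattern is built at extra cost. The attacked carbon is benzylic to a 2,4-dioxygenated ring and prone to ionisation, and the ring-closing acid meets the olefins and the tertiary carbinol. The chosen plan has O1 in place from the first compound and sets C2 under catalyst control.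

Alternative 2: Cut C4–C4a. Forward: intramolecular Friedel–Crafts (Houben–Hoesch-type) acylation of the aryl ether acid A3, closing ring C from the carbonyl side after O1–C2 has been made by etherification. Grounds against: the ether of A3 requires substitution at a benzylic carbinol carbon carrying an o,p-dioxygenated aryl group by a di-ortho-substituted phenol, where ionisation would erode the future C2 configuration. The ring A oxygens are again undifferentiated, and acylating acids are incompatible with the acetals, olefins and tertiary carbinol. More steps and less control than the chosen plan.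

Alternative 3: Cut the bond between the lavandulyl stereocentre C2'' and its prenyl CH2, copying the biosynthesis in which an 8-prenyl flavonoid is prenylated at C2'' of the prenyl group. Forward: the 8-prenyl dihydroflavonol A4 is treated with a dimethylallyl cation equivalent (5, AgOTf); C–C bond formation at C2'' gives a C3'' cation that loses a methyl proton to form the isopropenyl group. Grounds against: short, but nothing controls the new stereocentre, which is remote from C2/C3. The C3'' cation is positioned to be trapped by O7 as a chroman, and ring B and the product olefins compete for the cation. The chosen plan imports this centre ready-made with auxiliary control.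

Key step: step 14

Remark: MOM = methoxymethyl, TES = triethylsilyl; 1, 2, 5, 10, 12 and 16 are taken as commercial; the descriptor change at the side-chain stereocentre from R (9, 23) to S (24 onward) follows from the priority rules only, the spatial arrangement being unchanged.

## Steps

Step 1
Reactants: 1 (4R)-4-benzyl-1,3-oxazolidin-2-one; 2 3-methylbut-2-enoyl chloride
Product: 4 (4R)-4-benzyl-3-(3-methylbut-2-enoyl)-1,3-oxazolidin-2-one, via lithium oxazolidinide 3 (not isolated)
Conditions: n-BuLi, THF, −78 °C; then 2, −78 → 0 °C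
Reagents that add atoms: none
Why: N-acylation of the lithiated oxazolidinone by the acid chloride, the standard way to attach the auxiliary; no stereocentre is touched.

Step 2
Reactants: 4 (4R)-4-benzyl-3-(3-methylbut-2-enoyl)-1,3-oxazolidin-2-one; 5 1-bromo-3-methylbut-2-ene
Product: 7 (4R)-4-benzyl-3-[(2R)-5-methyl-2-(prop-1-en-2-yl)hex-4-enoyl]-1,3-oxazolidin-2-one, via sodium dienolate 6 (not isolated)
Conditions: NaN(SiMe3)2, THF, −78 °C; then 5, −78 → −40 °C
Reagents that add atoms: none
Why: Evans-type auxiliary alkylation: γ-deprotonation gives the chelated Z-dienolate, which should be alkylated at its α-carbon (kinetic site, deconjugating to the isopropenyl group) on the face away from the benzyl group. With the R auxiliary this should set the 2R centre (isopropenyl outranks the incoming CH2, so the descriptor is opposite to that of the familiar propionate case).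

Step 3
Reactants: 7 (4R)-4-benzyl-3-[(2R)-5-methyl-2-(prop-1-en-2-yl)hex-4-enoyl]-1,3-oxazolidin-2-one
Product: 8 (2R)-5-methyl-2-(prop-1-en-2-yl)hex-4-en-1-ol [(R)-lavandulol]
Conditions: LiBH4, H2O (1 equiv), Et2O, 0 °C
Reagents that add atoms: none
Why: Reductive cleavage of the N-acyl oxazolidinone to the primary alcohol; the weakly basic hydride should not epimerise or conjugate the β,γ-unsaturated α-centre, and auxiliary 1 is recovered.

Step 4
Reactants: 8 (2R)-5-methyl-2-(prop-1-en-2-yl)hex-4-en-1-ol
Product: 9 (2R)-1-iodo-5-methyl-2-(prop-1-en-2-yl)hex-4-ene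
Conditions: I2, PPh3, imidazole, CH2Cl2, 0 °C → rt
Reagents that add atoms: iodine, II
Why: Appel-type iodination by SN2 displacement at the primary carbon; the adjacent stereocentre is not involved.

Step 5
Reactants: 10 2-methylbut-3-en-2-ol
Product: 11 triethyl[(2-methylbut-3-en-2-yl)oxy]silane
Conditions: Et3SiOTf, 2,6-lutidine, CH2Cl2, 0 °C
Reagents that add atoms: triethylsilyl trifluoromethanesulfonate, CC[Si](CC)(CC)OS(=O)(=O)C(F)(F)F
Why: Silylation of a tertiary alcohol with a silyl triflate; the ether masks the hydroxyl through both couplings and the enolate step.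

Step 6
Reactants: 12 4-bromobenzene-1,3-diol
Product: 13 1-bromo-2,4-bis(methoxymethoxy)benzene
Conditions: MOMCl, i-Pr2NEt, CH2Cl2, 0 °C → rt
Reagents that add atoms: chloromethyl methyl ether, COCCl
Why: Williamson-type acetalisation of both phenols, giving ethers stable to organolithium, aqueous base and enolate chemistry.

Step 7
Reactants: 13 1-bromo-2,4-bis(methoxymethoxy)benzene
Product: 15 [2,4-bis(methoxymethoxy)phenyl]boronic acid, via aryllithium 14 (not isolated)
Conditions: n-BuLi, THF, −78 °C; B(OiPr)3, −78 °C → rt; aq NH4Cl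
Reagents that add atoms: triisopropyl borate, CC(C)OB(OC(C)C)OC(C)C; water, O
Why: Bromine–lithium exchange is faster than ortho-lithiation between the two acetals, so boron is placed at C1; the borate is hydrolysed under near-neutral conditions that spare the acetals.

Step 8
Reactants: 16 5,7-dihydroxy-4H-chromen-4-one
Product: 17 5-hydroxy-7-(methoxymethoxy)-4H-chromen-4-one
Conditions: MOMCl (1.05 equiv), i-Pr2NEt, CH2Cl2, 0 °C → rt
Reagents that add atoms: chloromethyl methyl ether, COCCl
Why: The 7-OH is the acidic, vinylogous-acid phenol, whereas the 5-OH is locked in a hydrogen bond to C4=O; selective mono-O-alkylation at O7 should follow.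

Step 9
Reactants: 17 5-hydroxy-7-(methoxymethoxy)-4H-chromen-4-one
Product: 18 5-hydroxy-6-iodo-7-(methoxymethoxy)-4H-chromen-4-one
Conditions: BnMe3N·ICl2, CaCO3, CH2Cl2/MeOH, rt
Reagents that add atoms: benzyltrimethylammonium dichloroiodate, C[N+](C)(C)Cc1ccccc1.Cl[I-]Cl
Why: Electrophilic aromatic iodination; with this reagent 5-hydroxy-7-alkoxy benzopyranones are iodinated ortho to the free chelated phenol (C6) and not at C8. The pyranone C3 is much less nucleophilic than ring A.

Step 10
Reactants: 11 triethyl[(2-methylbut-3-en-2-yl)oxy]silane; 18 5-hydroxy-6-iodo-7-(methoxymethoxy)-4H-chromen-4-one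
Product: 20 5-hydroxy-7-(methoxymethoxy)-6-[3-methyl-3-(triethylsilyloxy)butyl]-4H-chromen-4-one, via alkylborane 19 (not isolated)
Conditions: 11 (slight excess), 9-BBN dimer, THF, 0 °C → rt; then 18, Pd(dppf)Cl2, aq K3PO4, DMF, 50 °C
Reagents that add atoms: none
Why: Anti-Markovnikov hydroboration of the monosubstituted alkene, then B-alkyl Suzuki–Miyaura coupling with the aryl iodide. The alkene is used in slight excess so that no B–H remains to reduce the pyranone.

Step 11
Reactants: 20 5-hydroxy-7-(methoxymethoxy)-6-[3-methyl-3-(triethylsilyloxy)butyl]-4H-chromen-4-one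
Product: 21 5-hydroxy-8-iodo-7-(methoxymethoxy)-6-[3-methyl-3-(triethylsilyloxy)butyl]-4H-chromen-4-one
Conditions: BnMe3N·ICl2, CaCO3, CH2Cl2/MeOH, rt
Reagents that add atoms: benzyltrimethylammonium dichloroiodate, C[N+](C)(C)Cc1ccccc1.Cl[I-]Cl
Why: C8 is the only unsubstituted position of ring A and is para to the free phenol, so the iodination needs no regiocontrol; CaCO3 buffers the HCl and protects the acetal and silyl ether.

Step 12
Reactants: 21 5-hydroxy-8-iodo-7-(methoxymethoxy)-6-[3-methyl-3-(triethylsilyloxy)butyl]-4H-chromen-4-one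
Product: 22 8-iodo-5,7-bis(methoxymethoxy)-6-[3-methyl-3-(triethylsilyloxy)butyl]-4H-chromen-4-one
Conditions: MOMCl, K2CO3, acetone, reflux
Reagents that add atoms: chloromethyl methyl ether, COCCl
Why: O-alkylation of the chelated phenol under forcing carbonate conditions; it removes the last acidic proton before the organozinc and enolate steps.

Step 13
Reactants: 9 (2R)-1-iodo-5-methyl-2-(prop-1-en-2-yl)hex-4-ene; 22 8-iodo-5,7-bis(methoxymethoxy)-6-[3-methyl-3-(triethylsilyloxy)butyl]-4H-chromen-4-one
Product: 24 5,7-bis(methoxymethoxy)-6-[3-methyl-3-(triethylsilyloxy)butyl]-8-[(2S)-5-methyl-2-(prop-1-en-2-yl)hex-4-en-1-yl]-4H-chromen-4-one, via lavandulylzinc iodide 23 (not isolated)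
Conditions: 9, activated Zn dust, LiCl, THF, 40 °C; then 22, Pd(OAc)2, SPhos, THF, 45 °C
Reagents that add atoms: none
Why: LiCl-mediated zinc insertion into the primary iodide, then Negishi coupling; the bulky biarylphosphine should make reductive elimination faster than β-hydride elimination. The stereocentre is β to zinc and takes no part, and the alkylzinc tolerates the pyranone carbonyl.

Step 14
Reactants: 24 5,7-bis(methoxymethoxy)-6-[3-methyl-3-(triethylsilyloxy)butyl]-8-[(2S)-5-methyl-2-(prop-1-en-2-yl)hex-4-en-1-yl]-4H-chromen-4-one; 15 [2,4-bis(methoxymethoxy)phenyl]boronic acid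
Product: 25 (2S)-2-[2,4-bis(methoxymethoxy)phenyl]-5,7-bis(methoxymethoxy)-6-[3-methyl-3-(triethylsilyloxy)butyl]-8-[(2S)-5-methyl-2-(prop-1-en-2-yl)hex-4-en-1-yl]-2,3-dihydro-4H-chromen-4-one
Conditions: [RhCl(C2H4)2]2 (3 mol %), (S)-6,6'-dimethoxy-2,2'-bis[bis(3,4,5-trifluorophenyl)phosphino]-1,1'-biphenyl (6.6 mol %), aq KOH (0.1 equiv), toluene/H2O, 40 °C; 15 (3 equiv) in portions
Reagents that add atoms: none
Why: The hydroxorhodium–bisphosphine complex formed in situ transmetalates with 15 to an arylrhodium species, the C2=C3 bond of 24 coordinates and inserts so that the aryl group is delivered to C2, and the resulting oxa-π-allyl rhodium enolate is hydrolysed by water to ketone 25 with return of the hydroxorhodium catalyst. The closest known reaction type is the Hayashi–Miyaura asymmetric 1,4-addition of arylboronic acids to chromones, for which electron-poor biaryl bisphosphines are established ligands. No ring is closed: ring C is already present in 24, which is why O1 is fixed next to C8 before any ring C stereocentre exists. The new stereocentre C2 is set by the catalyst, the C2-symmetric ligand selecting one enantioface of the flat C2=C3 bond; the S ligand is proposed by analogy with the sense for cyclic enones (S ligand, S β-aryl ketone), and the antipodal ligand is available should a model chromone show the opposite sense. The side-chain stereocentre is too far from C2 to matter, so one diastereomer is expected under catalyst control. The step needs 1,4- over 1,2-addition and no carbometalation of the three isolated olefins; the polarised enone secures this because arylrhodium species do not insert into unactivated alkenes. It also needs protonation of the rhodium enolate to outrun β-elimination of the O1 aryloxide, which the excess of water, the moderate temperature and the poor overlap of the C2–O1 bond with the enolate π system should secure. Protodeboronation of the electron-rich ortho-alkoxy acid 15 is offset by using it in excess and in portions.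

Step 15
Reactants: 25 (2S)-2-[2,4-bis(methoxymethoxy)phenyl]-5,7-bis(methoxymethoxy)-6-[3-methyl-3-(triethylsilyloxy)butyl]-8-[(2S)-5-methyl-2-(prop-1-en-2-yl)hex-4-en-1-yl]-2,3-dihydro-4H-chromen-4-one
Product: 27 (2R,3R)-2-[2,4-bis(methoxymethoxy)phenyl]-3-hydroxy-5,7-bis(methoxymethoxy)-6-[3-methyl-3-(triethylsilyloxy)butyl]-8-[(2S)-5-methyl-2-(prop-1-en-2-yl)hex-4-en-1-yl]-2,3-dihydro-4H-chromen-4-one, via potassium enolate 26 (not isolated)
Conditions: KN(SiMe3)2, THF, −78 °C; 2-(phenylsulfonyl)-3-phenyloxaziridine, −78 °C; aq NH4Cl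
Reagents that add atoms: 2-(phenylsulfonyl)-3-phenyloxaziridine, O=S(=O)(c1ccccc1)N1OC1c1ccccc1
Why: Davis-type enolate hydroxylation: the oxaziridine should transfer oxygen to C3 of the kinetic enolate on the face opposite the C2 aryl group, giving the 2,3-trans ketol (3R) by 1,2-induction. The oxidant does not epoxidise isolated olefins at −78 °C. C2 becomes R only because the new C3 oxygen changes the priorities.

Step 16
Reactants: 27 (2R,3R)-2-[2,4-bis(methoxymethoxy)phenyl]-3-hydroxy-5,7-bis(methoxymethoxy)-6-[3-methyl-3-(triethylsilyloxy)butyl]-8-[(2S)-5-methyl-2-(prop-1-en-2-yl)hex-4-en-1-yl]-2,3-dihydro-4H-chromen-4-one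
Product: 29 (2R,3R)-2-(2,4-dihydroxyphenyl)-3,5,7-trihydroxy-6-(3-hydroxy-3-methylbutyl)-8-[(2S)-5-methyl-2-(prop-1-en-2-yl)hex-4-en-1-yl]-2,3-dihydro-4H-chromen-4-one, via triethylsilyl ether 28 (not isolated)
Conditions: Me3SiOTf, 2,2'-bipyridyl, MeCN, 0 °C → rt; H2O; then HF·pyridine, pyridine, THF, 0 °C → rt
Reagents that add atoms: none
Why: The bipyridyl-buffered silyl triflate converts aryl MOM ethers into aryl silyl ethers without free protic acid, and water then releases the phenols; the lavandulyl olefins and the tertiary centre should therefore not ionise towards chromans. Buffered fluoride then cleaves the tertiary TES ether and any residual O–SiMe3 group; no stereocentre is touched.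

## Compound list

1 | (4R)-4-benzyl-1,3-oxazolidin-2-one | O=C1N[C@H](Cc2ccccc2)CO1 | starting material
2 | 3-methylbut-2-enoyl chloride | CC(C)=CC(=O)Cl | starting material
3 | lithium (4R)-4-benzyl-2-oxo-1,3-oxazolidin-3-ide | [Li+].O=C1[N-][C@H](Cc2ccccc2)CO1 | intermediate
4 | (4R)-4-benzyl-3-(3-methylbut-2-enoyl)-1,3-oxazolidin-2-one | CC(C)=CC(=O)N1[C@H](Cc2ccccc2)COC1=O | intermediate
5 | 1-bromo-3-methylbut-2-ene | CC(C)=CCBr | starting material
6 | sodium (1Z)-1-[(4R)-4-benzyl-2-oxo-1,3-oxazolidin-3-yl]-3-methylbuta-1,3-dien-1-olate | [Na+].[O-]/C(=C\C(C)=C)N1[C@H](Cc2ccccc2)COC1=O | intermediate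
7 | (4R)-4-benzyl-3-[(2R)-5-methyl-2-(prop-1-en-2-yl)hex-4-enoyl]-1,3-oxazolidin-2-one | C=C(C)[C@@H](CC=C(C)C)C(=O)N1[C@H](Cc2ccccc2)COC1=O | intermediate
8 | (2R)-5-methyl-2-(prop-1-en-2-yl)hex-4-en-1-ol [(R)-lavandulol] | C=C(C)[C@@H](CC=C(C)C)CO | intermediate
9 | (2R)-1-iodo-5-methyl-2-(prop-1-en-2-yl)hex-4-ene | C=C(C)[C@@H](CC=C(C)C)CI | intermediate
10 | 2-methylbut-3-en-2-ol | C=CC(C)(C)O | starting material
11 | triethyl[(2-methylbut-3-en-2-yl)oxy]silane | C=CC(C)(C)O[Si](CC)(CC)CC | intermediate
12 | 4-bromobenzene-1,3-diol | Oc1ccc(Br)c(O)c1 | starting material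
13 | 1-bromo-2,4-bis(methoxymethoxy)benzene | COCOc1ccc(Br)c(OCOC)c1 | intermediate
14 | [2,4-bis(methoxymethoxy)phenyl]lithium | [Li]c1ccc(OCOC)cc1OCOC | intermediate
15 | [2,4-bis(methoxymethoxy)phenyl]boronic acid | OB(O)c1ccc(OCOC)cc1OCOC | intermediate
16 | 5,7-dihydroxy-4H-chromen-4-one | O=c1ccoc2cc(O)cc(O)c12 | starting material
17 | 5-hydroxy-7-(methoxymethoxy)-4H-chromen-4-one | O=c1ccoc2cc(OCOC)cc(O)c12 | intermediate
18 | 5-hydroxy-6-iodo-7-(methoxymethoxy)-4H-chromen-4-one | O=c1ccoc2cc(OCOC)c(I)c(O)c12 | intermediate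
19 | 9-[3-methyl-3-(triethylsilyloxy)butyl]-9-borabicyclo[3.3.1]nonane | CC[Si](CC)(CC)OC(C)(C)CCB1C2CCCC1CCC2 | intermediate
20 | 5-hydroxy-7-(methoxymethoxy)-6-[3-methyl-3-(triethylsilyloxy)butyl]-4H-chromen-4-one | O=c1ccoc2cc(OCOC)c(CCC(C)(C)O[Si](CC)(CC)CC)c(O)c12 | intermediate
21 | 5-hydroxy-8-iodo-7-(methoxymethoxy)-6-[3-methyl-3-(triethylsilyloxy)butyl]-4H-chromen-4-one | O=c1ccoc2c(I)c(OCOC)c(CCC(C)(C)O[Si](CC)(CC)CC)c(O)c12 | intermediate
22 | 8-iodo-5,7-bis(methoxymethoxy)-6-[3-methyl-3-(triethylsilyloxy)butyl]-4H-chromen-4-one | O=c1ccoc2c(I)c(OCOC)c(CCC(C)(C)O[Si](CC)(CC)CC)c(OCOC)c12 | intermediate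
23 | iodo[(2R)-5-methyl-2-(prop-1-en-2-yl)hex-4-en-1-yl]zinc | C=C(C)[C@@H](CC=C(C)C)C[Zn]I | intermediate
24 | 5,7-bis(methoxymethoxy)-6-[3-methyl-3-(triethylsilyloxy)butyl]-8-[(2S)-5-methyl-2-(prop-1-en-2-yl)hex-4-en-1-yl]-4H-chromen-4-one | O=c1ccoc2c(C[C@H](CC=C(C)C)C(C)=C)c(OCOC)c(CCC(C)(C)O[Si](CC)(CC)CC)c(OCOC)c12 | intermediate
25 | (2S)-2-[2,4-bis(methoxymethoxy)phenyl]-5,7-bis(methoxymethoxy)-6-[3-methyl-3-(triethylsilyloxy)butyl]-8-[(2S)-5-methyl-2-(prop-1-en-2-yl)hex-4-en-1-yl]-2,3-dihydro-4H-chromen-4-one | C=C(C)[C@@H](CC=C(C)C)Cc1c(OCOC)c(CCC(C)(C)O[Si](CC)(CC)CC)c(OCOC)c2c1O[C@H](c1ccc(OCOC)cc1OCOC)CC2=O | intermediate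
26 | potassium enolate of 25 (potassium 2H-chromen-4-olate, C3=C4) | C=C(C)[C@@H](CC=C(C)C)Cc1c(OCOC)c(CCC(C)(C)O[Si](CC)(CC)CC)c(OCOC)c2c1O[C@H](c1ccc(OCOC)cc1OCOC)C=C2[O-].[K+] | intermediate
27 | (2R,3R)-2-[2,4-bis(methoxymethoxy)phenyl]-3-hydroxy-5,7-bis(methoxymethoxy)-6-[3-methyl-3-(triethylsilyloxy)butyl]-8-[(2S)-5-methyl-2-(prop-1-en-2-yl)hex-4-en-1-yl]-2,3-dihydro-4H-chromen-4-one | C=C(C)[C@@H](CC=C(C)C)Cc1c(OCOC)c(CCC(C)(C)O[Si](CC)(CC)CC)c(OCOC)c2c1O[C@H](c1ccc(OCOC)cc1OCOC)[C@@H](O)C2=O | intermediate
28 | (2R,3R)-2-(2,4-dihydroxyphenyl)-3,5,7-trihydroxy-6-[3-methyl-3-(triethylsilyloxy)butyl]-8-[(2S)-5-methyl-2-(prop-1-en-2-yl)hex-4-en-1-yl]-2,3-dihydro-4H-chromen-4-one | C=C(C)[C@@H](CC=C(C)C)Cc1c(O)c(CCC(C)(C)O[Si](CC)(CC)CC)c(O)c2c1O[C@H](c1ccc(O)cc1O)[C@@H](O)C2=O | intermediate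
29 | (2R,3R)-2-(2,4-dihydroxyphenyl)-3,5,7-trihydroxy-6-(3-hydroxy-3-methylbutyl)-8-[(2S)-5-methyl-2-(prop-1-en-2-yl)hex-4-en-1-yl]-2,3-dihydro-4H-chromen-4-one | C=C(C)[C@@H](CC=C(C)C)Cc1c(O)c(CCC(C)(C)O)c(O)c2c1O[C@H](c1ccc(O)cc1O)[C@@H](O)C2=O | target

## Step count and least certain steps

Total step count: 16. Longest linear sequence: 9 steps (16 → 29, steps 8 to 16); the side-chain branch (steps 1 to 4), the alkene (step 5) and ring B (steps 6 and 7) are made in parallel.

**Step 14 (key).** Most likely failure: protodeboronation of 15 outrunning a slow transmetalation and insertion, because the aryl group carries an ortho-alkoxy substituent and the enone is a donor-substituted vinylogous ester. A second risk is loss of enantiopurity through reversible opening of ring C at the rhodium enolate stage. Fallback, from 24 back to 25, closing O1–C2 instead of forming C2–C1':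
- Aqueous KOH in EtOH at reflux should open the pyranone of 24 and expel C2 as formate, giving 1-[2-hydroxy-4,6-bis(methoxymethoxy)-5-[3-methyl-3-(triethylsilyloxy)butyl]-3-[(2S)-5-methyl-2-(prop-1-en-2-yl)hex-4-en-1-yl]phenyl]ethan-1-one F1. Its only free phenol is the former O1, so the regiochemistry is kept.
- Claisen–Schmidt condensation (KOH, EtOH, rt) with 2,4-bis(methoxymethoxy)benzaldehyde F2, obtained from aryllithium 14 and DMF, should give the (E)-2'-hydroxychalcone F3.
- NaOAc in EtOH at reflux should close F3 by oxa-Michael addition, without control at C2, to 25 and its (2R)-epimer F4.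
- Noyori-type transfer hydrogenation with Rh(C5Me5)Cl[(R,R)-TsDPEN] and HCO2H/Et3N, which by the usual sense forms 4R benzylic alcohols through the cis-selective pathway, should reduce F4 faster, to the (2R,4R)-cis-flavan-4-ol F5. F5 is removed by chromatography and the unchanged ketone is 25.

**Step 13.** Most likely failure: β-hydride elimination from the alkylpalladium intermediate (the β-hydrogen is tertiary and allylic), combined with slow transmetalation to the di-ortho-oxygenated arylpalladium iodide, leading to reduction of 22 and loss of the organozinc. Fallback, from 9 back to 24, with boron as the transferring metal under slow-release conditions: iodine–lithium exchange on 9 (t-BuLi, Et2O, −78 °C), B(OMe)3, then aqueous KHF2 should give potassium trifluoro[(2R)-5-methyl-2-(prop-1-en-2-yl)hex-4-en-1-yl]borate F6. Suzuki–Miyaura coupling of F6 with 22 (Pd(OAc)2, RuPhos, K2CO3, toluene/H2O, 80 °C) should give 24.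

**Step 15.** Most likely failure: β-elimination of the O1 aryloxide from the potassium enolate (retro-oxa-Michael opening of ring C), which would scramble C2 on reclosure; addition of the enolate to the sulfonimine by-product is a lesser risk. Fallback, from 25 back to 27, avoiding a free metal enolate: LiN(SiMe3)2 is added to 25 and Me3SiCl in THF at −78 °C (internal quench) to give the silyl enol ether (2S)-2-[2,4-bis(methoxymethoxy)phenyl]-5,7-bis(methoxymethoxy)-6-[3-methyl-3-(triethylsilyloxy)butyl]-8-[(2S)-5-methyl-2-(prop-1-en-2-yl)hex-4-en-1-yl]-4-(trimethylsilyloxy)-2H-chromene F7. Rubottom oxidation with dimethyldioxirane (1.0 equiv, acetone, −78 °C), anti to the C2 aryl group, followed by citric acid in MeOH, should give 27. The electron-rich enol ether should react before the isolated olefins if the oxidant is not used in excess.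

**Step 9.** Most likely failure: loss of regiocontrol, with attack at C8 or twofold iodination, because C6 and C8 are each activated by three oxygens. Fallback, from 17 back to 20, relying on a sigmatropic shift that can only reach C6:
- O-allylation of the chelated phenol (allyl bromide, K2CO3, DMF, 60 °C) should give 7-(methoxymethoxy)-5-(prop-2-en-1-yloxy)-4H-chromen-4-one F8.
- Aromatic Claisen rearrangement (N,N-diethylaniline, 190 °C) delivers the allyl group to C6, the only ortho position of O5, giving 5-hydroxy-7-(methoxymethoxy)-6-(prop-2-en-1-yl)-4H-chromen-4-one F9.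
- Cross-metathesis with 2-methylbut-2-ene (second-generation Grubbs catalyst RuCl2(H2IMes)(PCy3)(=CHPh), CH2Cl2, 40 °C) should give 5-hydroxy-7-(methoxymethoxy)-6-(3-methylbut-2-en-1-yl)-4H-chromen-4-one F10.
- Mukaiyama hydration (Co(acac)2, PhSiH3, O2, THF/i-PrOH) should give 5-hydroxy-6-(3-hydroxy-3-methylbutyl)-7-(methoxymethoxy)-4H-chromen-4-one F11.
- Et3SiOTf and 2,6-lutidine, then K2CO3 in MeOH to free any silylated phenol, should give 20.

## Further compounds

F1 | step 14 | 1-[2-hydroxy-4,6-bis(methoxymethoxy)-5-[3-methyl-3-(triethylsilyloxy)butyl]-3-[(2S)-5-methyl-2-(prop-1-en-2-yl)hex-4-en-1-yl]phenyl]ethan-1-one | C=C(C)[C@@H](CC=C(C)C)Cc1c(OCOC)c(CCC(C)(C)O[Si](CC)(CC)CC)c(OCOC)c(C(C)=O)c1O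
F2 | step 14 | 2,4-bis(methoxymethoxy)benzaldehyde | COCOc1ccc(C=O)c(OCOC)c1
F3 | step 14 | (2E)-3-[2,4-bis(methoxymethoxy)phenyl]-1-[2-hydroxy-4,6-bis(methoxymethoxy)-5-[3-methyl-3-(triethylsilyloxy)butyl]-3-[(2S)-5-methyl-2-(prop-1-en-2-yl)hex-4-en-1-yl]phenyl]prop-2-en-1-one | C=C(C)[C@@H](CC=C(C)C)Cc1c(OCOC)c(CCC(C)(C)O[Si](CC)(CC)CC)c(OCOC)c(C(=O)/C=C/c2ccc(OCOC)cc2OCOC)c1O
F4 | step 14 | (2R)-2-[2,4-bis(methoxymethoxy)phenyl]-5,7-bis(methoxymethoxy)-6-[3-methyl-3-(triethylsilyloxy)butyl]-8-[(2S)-5-methyl-2-(prop-1-en-2-yl)hex-4-en-1-yl]-2,3-dihydro-4H-chromen-4-one | C=C(C)[C@@H](CC=C(C)C)Cc1c(OCOC)c(CCC(C)(C)O[Si](CC)(CC)CC)c(OCOC)c2c1O[C@@H](c1ccc(OCOC)cc1OCOC)CC2=O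
F5 | step 14 | (2R,4R)-2-[2,4-bis(methoxymethoxy)phenyl]-5,7-bis(methoxymethoxy)-6-[3-methyl-3-(triethylsilyloxy)butyl]-8-[(2S)-5-methyl-2-(prop-1-en-2-yl)hex-4-en-1-yl]-3,4-dihydro-2H-chromen-4-ol | C=C(C)[C@@H](CC=C(C)C)Cc1c(OCOC)c(CCC(C)(C)O[Si](CC)(CC)CC)c(OCOC)c2c1O[C@@H](c1ccc(OCOC)cc1OCOC)C[C@H]2O
F6 | step 13 | potassium trifluoro[(2R)-5-methyl-2-(prop-1-en-2-yl)hex-4-en-1-yl]borate | C=C(C)[C@@H](CC=C(C)C)C[B-](F)(F)F.[K+]
F7 | step 15 | (2S)-2-[2,4-bis(methoxymethoxy)phenyl]-5,7-bis(methoxymethoxy)-6-[3-methyl-3-(triethylsilyloxy)butyl]-8-[(2S)-5-methyl-2-(prop-1-en-2-yl)hex-4-en-1-yl]-4-(trimethylsilyloxy)-2H-chromene | C=C(C)[C@@H](CC=C(C)C)Cc1c(OCOC)c(CCC(C)(C)O[Si](CC)(CC)CC)c(OCOC)c2c1O[C@H](c1ccc(OCOC)cc1OCOC)C=C2O[Si](C)(C)C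
F8 | step 9 | 7-(methoxymethoxy)-5-(prop-2-en-1-yloxy)-4H-chromen-4-one | O=c1ccoc2cc(OCOC)cc(OCC=C)c12
F9 | step 9 | 5-hydroxy-7-(methoxymethoxy)-6-(prop-2-en-1-yl)-4H-chromen-4-one | O=c1ccoc2cc(OCOC)c(CC=C)c(O)c12
F10 | step 9 | 5-hydroxy-7-(methoxymethoxy)-6-(3-methylbut-2-en-1-yl)-4H-chromen-4-one | O=c1ccoc2cc(OCOC)c(CC=C(C)C)c(O)c12
F11 | step 9 | 5-hydroxy-6-(3-hydroxy-3-methylbutyl)-7-(methoxymethoxy)-4H-chromen-4-one | O=c1ccoc2cc(OCOC)c(CCC(C)(C)O)c(O)c12
A1 | alternative 1 | (2E)-3-[2,4-bis(methoxymethoxy)phenyl]-1-[2,4,6-tris(methoxymethoxy)-3-[3-methyl-3-(triethylsilyloxy)butyl]-5-[(2S)-5-methyl-2-(prop-1-en-2-yl)hex-4-en-1-yl]phenyl]prop-2-en-1-one | C=C(C)[C@@H](CC=C(C)C)Cc1c(OCOC)c(CCC(C)(C)O[Si](CC)(CC)CC)c(OCOC)c(C(=O)/C=C/c2ccc(OCOC)cc2OCOC)c1OCOC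
A2 | alternative 1 | [(2R,3S)-3-[2,4-bis(methoxymethoxy)phenyl]oxiran-2-yl][2,4,6-tris(methoxymethoxy)-3-[3-methyl-3-(triethylsilyloxy)butyl]-5-[(2S)-5-methyl-2-(prop-1-en-2-yl)hex-4-en-1-yl]phenyl]methanone | C=C(C)[C@@H](CC=C(C)C)Cc1c(OCOC)c(CCC(C)(C)O[Si](CC)(CC)CC)c(OCOC)c(C(=O)[C@@H]2O[C@H]2c3ccc(OCOC)cc3OCOC)c1OCOC
A3 | alternative 2 | (2R,3R)-3-[2,4-bis(methoxymethoxy)phenyl]-2-hydroxy-3-[3,5-bis(methoxymethoxy)-4-[3-methyl-3-(triethylsilyloxy)butyl]-2-[(2S)-5-methyl-2-(prop-1-en-2-yl)hex-4-en-1-yl]phenoxy]propanoic acid | C=C(C)[C@@H](CC=C(C)C)Cc1c(OCOC)c(CCC(C)(C)O[Si](CC)(CC)CC)c(OCOC)cc1O[C@H](c1ccc(OCOC)cc1OCOC)[C@@H](O)C(=O)O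
A4 | alternative 3 | (2R,3R)-2-[2,4-bis(methoxymethoxy)phenyl]-3-hydroxy-5,7-bis(methoxymethoxy)-8-(3-methylbut-2-en-1-yl)-6-[3-methyl-3-(triethylsilyloxy)butyl]-2,3-dihydro-4H-chromen-4-one | CC(C)=CCc1c(OCOC)c(CCC(C)(C)O[Si](CC)(CC)CC)c(OCOC)c2c1O[C@H](c1ccc(OCOC)cc1OCOC)[C@@H](O)C2=O
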